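An easy step starts the reckoning: on Wednesday's run side product B rises from 9 % at 0.667 min to 19 % at 4.00 min while substrate stands at 16 % to 15 %, and on Monday's run it rises from 32 % at 2.50 min to 38 % at 4.00 min while substrate goes from 20 % to 16 %. Divide each rate by the square of the mean c(substrate) and you read 1.25 mM⁻¹ min⁻¹ on Wednesday's run and 1.23 mM⁻¹ min⁻¹ on Monday's, close together although the charges of reagent differ, 2.7 equiv against 1.3 equiv. Their mean, 1.24 mM⁻¹ min⁻¹, is what you carry: the drain constant, a second-order rate constant for substrate lost to side product B, and a reading with the scatter of the readings in it.

| flask | substrate | reagent | remark | time |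
|---|---|---|---|---|
| Monday's | 1 mM | 1.3 equiv | run made earlier |  |
| Wednesday's | 1 mM | 2.7 equiv | run made earlier |  |
| midnight | 1.0 mM | 0.900 equiv |  | 6.0 min |
| dusk | 1.0 mM | 1.40 equiv |  | 6.0 min |
| winter | 1.0 mM | 2.00 equiv |  | 6.0 min |

| run | time / min | side product A / % | side product B / % | substrate / % | target / % |
|---|---|---|---|---|---|
| Monday's | 0.333 | 2 | 13 | 41 | 43 |
| Monday's | 0.500 | 1 | 19 | 35 | 48 |
| Monday's | 1.00 | 5 | 26 | 29 | 47 |
| Monday's | 1.50 | 3 | 26 | 24 | 47 |
| Monday's | 2.50 | 3 | 32 | 20 | 41 |
| Monday's | 4.00 | 5 | 38 | 16 | 38 |
| Wednesday's | 0.667 | 1 | 9 | 16 | 70 |
| Wednesday's | 1.33 | 1 | 11 | 16 | 70 |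
| Wednesday's | 2.00 | 2 | 18 | 15 | 68 |
| Wednesday's | 3.00 | 3 | 19 | 16 | 67 |
| Wednesday's | 4.00 | 5 | 19 | 15 | 62 |

(readings scatter by 1.5 percentage points)

1. which of these there is most of at the end, counted by the substrate in it, midnight (side product A / target / substrate / side product B)
2. which of these there is most of at the end, counted by the substrate in it, dusk (side product A / target / substrate / side product B)
3. which of these there is most of at the end, counted by the substrate in it, winter (side product A / target / substrate / side product B)
4. how much there is at the end of the one of these that leads, in percent of the substrate charged: midnight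
5. how much there is at the end of the one of these that leads, in percent of the substrate charged: dusk
6. how much there is at the end of the one of these that leads, in percent of the substrate charged: winter

- percentages count the substrate that a species holds: one side product B counts as two
- what was read earlier has a scatter of 1.5 percentage points, one standard deviation

With 1 mM of substrate charged, as on Monday's run, the drain starts at 1.24 mM min⁻¹. What slows it is the fall of substrate, counted as a square: down by a factor of 5.95 at Monday's first reading, by a further 6.57 at its last, 39.1 together, which leaves a creep of 0.0318 mM min⁻¹, far below the start. So you can estimate the end of dusk as Monday's last reading plus that creep held steady: over the remaining 2.00 min, side product B gains 6.4 percentage points on its 38 %, which makes your reckoning 44.4 %, more than the 38 % of target at that last reading. Dusk carries 1.40 equiv of reagent against Monday's 1.3 equiv, and Wednesday's run, with more reagent still, reads less side product B at 4.00 min, 19 % against 38 %, so this figure may lean high.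

The forecast, holding that side product B “tracks substrate squared, not reagent”, names side product B at midnight with 56 % (50 % to 62 %), side product B at dusk with 41 % (37 % to 46 %), and target at winter with 49 % (44 % to 54 %). At dusk your figure stands above its value, though inside its range.

The flasks give side product B at midnight with 55.8 %, side product B at dusk with 44.1 %, and target at winter with 46.9 %, each leader as forecast and each amount inside its range.

    substrate + reagent ⇌ target (K = 2000 M⁻¹, k = 40.3 M⁻¹ s⁻¹)
    substrate → side product A (k = 7.01 × 10⁻⁴ s⁻¹)
    2 substrate → side product B (k = 9.29 M⁻¹ s⁻¹)
    2 substrate → self-condensation product (k = 0.0138 M⁻¹ s⁻¹)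

Dusk is not at rest at 6.00 min: with 15.5 % of its substrate free, the drain constant still gives 0.0298 min⁻¹ as a fraction of the charge. The flask like dusk but charged with 4.0 mM of substrate ends with 51.5 % of target and 38.8 % of side product B, and its 7.04 % of free substrate still gives 0.0246 min⁻¹ of its own charge. Left until 60.0 min, dusk holds 71.1 % of side product B, 19.3 % of side product A, and its target has fallen from 34.4 % to 6.96 %.

The numbers in the tables stem from a simulated flask from invented constants, noise included.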